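The readings were generated by integration from invented constants; the scatter is artificial.

Held against the charge, the last south reading falls short: complex with one exchanged and complex with two exchanged together make 74.9%, less than the whole of the starting complex.

| flask | starting complex | incoming ligand | remark | time |
|---|---|---|---|---|
| north | 1 mM | 1.1 mM | run made earlier |  |
| south | 1 mM | 2.5 mM | run made earlier |  |
| spring | 1.0 mM | 1.50 mM |  | 2.5 min |
| dusk | 1.0 mM | 2.00 mM |  | 2.5 min |
| noon | 1.0 mM | 3.00 mM |  | 2.5 min |

| run | time / s | complex with one exchanged / % | complex with two exchanged / % |
|---|---|---|---|
| north | 10.0 | 18.2 | 9.5 |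
| north | 12.0 | 20.4 | 10.0 |
| north | 20.0 | 28.5 | 10.5 |
| north | 40.0 | 40.8 | 8.1 |
| north | 80.0 | 48.8 | 6.2 |
| south | 15.0 | 35.5 | 22.8 |
| south | 30.0 | 45.3 | 22.9 |
| south | 50.0 | 51.5 | 23.1 |
| south | 60.0 | 51.4 | 23.1 |
| south | 80.0 | 52.1 | 22.8 |

(readings scatter by 0.5 percentage points)

* amount of complex with one exchanged at the end, in percent of the starting complex charged, for each flask in turn (spring, dusk, noon)

Minutes of the meeting. The analyst reported that in the south run the complex with one exchanged, written m, stood at 51.5% after 50.0 s and 52.1% after 80.0 s, while the complex with two exchanged, written b, went from 23.1% to 22.8%. She took this as a plateau, the changes lying within readings good to 0.5 percentage points.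

The kineticist proposed to freeze what stood still and read the second exchange as a quasi-equilibrium. He defined the exchange quotient Q as (b/m)(L/X), where L is the leaving ligand set free and X the free incoming ligand.

The analyst objected that neither L nor X was measured. The kineticist answered with an assumption: each starting complex charged has given up one ligand, the missing part included, and b has given up one more. L is then the charge of starting complex plus b, and X is the ligand charged minus L. On the south run this gives Q = 0.422.

The meeting agreed to freeze both Q and the sum of m and b, written s, at their south values, and to solve for b in each flask. That reckoning gives m = 64.9% for spring, 57.7% for dusk and 47.6% for noon, so it expects more in spring than in noon.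

The forecast, with 51.7%, 53% and 51.2%, gives a flatter row than this one and reads the plateau so: “This is an equilibrium, not exhaustion of ligand”.

The flasks give 56.6%, 54.2% and 48.1%.

    starting complex + incoming ligand ⇌ leaving ligand + complex with one exchanged (K = 42.0, k = 40.0 /M/s)
    complex with one exchanged + incoming ligand ⇌ leaving ligand + complex with two exchanged (K = 0.440, k = 190 /M/s)
    complex with two exchanged + incoming ligand ⇌ leaving ligand + complex with three exchanged (K = 0.100, k = 6.30 /M/s)
    complex with three exchanged + incoming ligand ⇌ leaving ligand + complex with four exchanged (K = 0.220, k = 3.30 /M/s)
    starting complex + complex with two exchanged → side product (k = 48.0 /M/s)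

Taken from what stood at the end, Q comes to 0.439 in spring and 0.440 in dusk. In dusk the complex with one exchanged has a half-life of 1.8 s by the forward second exchange alone, the other concentrations as charged, far shorter than the 2.5 min of the flask, yet it stands there at 54.2% because the back reaction of leaving ligand with complex with two exchanged restores it. Run without that back reaction, dusk ends with 0.0379% of complex with one exchanged.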